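(The numbers in the tables are simulated for substances that don't exist; noise was put on by code.)

The constants I need are two, and both have to be read from the earlier runs: how fast target is made, and how fast it is lost once made.

all flasks: free catalyst 0.5 mol%

| flask | starting material | second substrate | temperature | remark | time |
|---|---|---|---|---|---|
| dawn | 1 M | 0.67 equiv | 45 °C | run made earlier |  |
| winter | 1 M | 1.5 equiv | 60 °C | run made earlier |  |
| midnight | 0.50 M | 1 equiv | 45 °C | run made earlier |  |
| north-west | 1.0 M | 1.00 equiv | 70 °C |  | 25 min |
| north-east | 1.0 M | 1.00 equiv | 50 °C |  | 25 min |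

| run | time / min | target / % | starting material / % |
|---|---|---|---|
| dawn | 6.00 | 2.2 | 98.5 |
| dawn | 15.0 | 3.2 | 97.9 |
| dawn | 30.0 | 4.7 | 94.7 |
| dawn | 50.0 | 8.6 | 92.2 |
| winter | 6.00 | 3.9 | 95.4 |
| winter | 12.0 | 6.7 | 91.6 |
| winter | 20.0 | 8.3 | 88.7 |
| winter | 25.0 | 9.9 | 86.3 |
| midnight | 6.00 | 1.4 | 99.9 |
| midnight | 15.0 | 2.6 | 98.1 |
| midnight | 30.0 | 2.9 | 96.6 |
| midnight | 50.0 | 4.2 | 95.7 |

(readings scatter by 1 percentage point)



1. the winner by amount of target, in percent of the starting material charged; "neither" if no more than 2 percentage points parts them (north-west / north-east / neither)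
2. how much target is there at the end, in percent of the starting material charged: north-west
3. how much target is there at the end, in percent of the starting material charged: north-east

At the last reading of the dawn run, target and starting material add up to 101%. In the winter run, which is both hotter and richer in second substrate, they add up to 96.2%, and the gap to the charge is wider than at its first reading. Two scattered readings stand in it, so it is rough. I take it as target lost at a rate set by the concentration of target itself, which makes the loss first order:

gap at the last winter reading: 3.8 percentage points
mean target over that run: 5.96%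
loss constant, gap over mean target times time: 0.0255 min⁻¹

The natural log of two over this constant is the survival half-life, the first-order half-life of target against whatever consumes it: 27.2 min at 60 °C, as read from the scattered winter readings.

Making comes next, setting aside the difference in second substrate. Target plus gap gives 0.00548 min⁻¹ of the charge in winter, and dawn gives 0.00172 min⁻¹. Each new flask lies 0.667 of the dawn-to-winter step from winter, so I move making by a factor of 2.17, up for north-west and down for north-east. Lending that factor to the loss, target = making/loss × (1 − exp(−loss × time)) gives:

north-west: 16.1%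
north-east: 5.47%

That loan is the weak link. The dawn gap of 0.6 points at 30.0 min reads as a loss constant of 0.00666 min⁻¹, less than the loan implies. Each reading in that gap carries a scatter of 1 point, so this constant is rough too, and dawn and winter differ in second substrate as well as in temperature. So the loss gets its own factor, 2.45, and I commit to:

north-west: 15.0%
north-east: 5.56%

The forecast differs from my reckoning: 10% for north-west, 6.5% for north-east, and north-west the winner, on grounds that include “a modest temperature effect”.

The flask gives 17.6% in north-west and 5.37% in north-east, so north-west wins, and the forecast's north-west figure stands 7.6 points low.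

    2 starting material → self-condensation product (k = 3.00 × 10⁻⁶ M⁻¹ s⁻¹, Ea = 87.0 kJ mol⁻¹)
    starting material + free catalyst ⇌ catalyst intermediate A (K = 16.0 M⁻¹, k = 0.170 M⁻¹ s⁻¹, Ea = 71.0 kJ mol⁻¹, ΔH = 14.0 kJ mol⁻¹)
    target → over-reaction product (k = 0.00120 s⁻¹, Ea = 105 kJ mol⁻¹)
    free catalyst + target → spent catalyst (k = 3.10 × 10⁻⁴ M⁻¹ s⁻¹, Ea = 85.0 kJ mol⁻¹)
    catalyst intermediate A → free catalyst + target (k = 0.260 s⁻¹, Ea = 97.0 kJ mol⁻¹)
    catalyst intermediate B → free catalyst + second product (k = 0.0520 s⁻¹, Ea = 101 kJ mol⁻¹)
    second substrate + free catalyst ⇌ catalyst intermediate B (K = 1.10 M⁻¹, k = 0.310 M⁻¹ s⁻¹, Ea = 66.0 kJ mol⁻¹, ΔH = −38.0 kJ mol⁻¹)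
    (constants at 70 °C)

With the survival half-life moved by my loss factor, the time counts 2.25 half-lives in north-west and 0.375 in north-east. In north-west, target goes to over-reaction product with a half-life of 9.63 min at 70 °C, shorter than the time of 25 min, and at the end 22.5% of over-reaction product stands beside 17.6% of target. In north-east, the same step has a half-life of 94 min at 12.2 min, long against the time, and at the end 0.512% of over-reaction product stands beside 5.37% of target.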